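## Analysis of the target

Target 12 is a single benzene ring with four substituents: a free hydroxyl on C1, methoxy groups on C2 and C4, and an unbranched, saturated C21 chain on C6; C3 and C5 carry hydrogen. There is no stereocentre and no second ring, so the synthesis is a problem of regiochemistry on one arene and of telling three oxygen atoms apart. O1 and O4 are para to each other, which makes 12 a hydroquinone monoether. The free phenol, above all as its phenoxide in air, is easily oxidised to a 1,4-benzoquinone and is the only sensitive function; the methyl ethers and the chain are inert. The difficulty is twofold: the 1,2,4-trioxygenated, 6-alkylated pattern is not offered by a cheap arene, and a precursor with two free para hydroxyls could not be methylated reliably on O4 alone. The chain adds a practical problem, because all C21 intermediates are waxy and lipophilic, and regioisomers or chain homologues would be nearly inseparable; the chain length must therefore come from one pure building block and every ring functionalisation must be regiochemically clean. The plan rests on what remains when the oxygen on C4 is removed: a 1,2,3-trisubstituted benzene (C6 chain, O1, C2 methoxy) whose ring hydrogens sit on C3, C4 and C5, with C4–H the only one flanked by two hydrogens, meta to both outer substituents and para to O1. That 1,2,3-pattern, with a one-carbon handle where the chain belongs, is the substitution pattern of o-vanillin 1.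

## Retrosynthetic reasoning

The last forward operation forms no skeletal bond: the O1–H of 12 is traced back to the O1–Si bond of silyl ether 11. The phenol is the one oxidisable function, so it is uncovered only at the end, and its silyl mask keeps O1 different from O4 in the preceding steps.

Cutting the O4–CH3 bond of 11 leads to phenol 10, in which O4 is the only free hydroxyl. The methylation therefore needs no selectivity between the para oxygens; it only has to leave the O1–Si bond alone.

The strategic cut is the C4–O bond of 10, which goes back through aryl boronate 9 to a C4–H bond in arene 8. It is made here and not at C1–O or C2–O because C4 is the one oxygenated carbon whose removal leaves a pattern that exists in a commodity arene and also directs the return reaction. In 8 the ring hydrogens are on C3, C4 and C5, and only C4–H has no neighbouring substituent. The forward reaction has to replace exactly this hydrogen by oxygen, leave C3–H, C5–H and all aliphatic C–H bonds untouched, and deliver O4 as a free hydroxyl while O1 stays silylated.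

The chain of 8 is cut between its first and second carbon, after a double bond is reintroduced there (alkene 7). The benzylic carbon becomes the formyl carbon of aldehyde 3, and the other twenty carbons become phosphonium salt 5, which reacts as ylide 6. This cut is preferred to an aryl–alkyl cut because the formyl group of o-vanillin 1 already sits on the future C6 next to O1, so no aryl halide or aryl metal has to be made, and the whole chain length is set by one pure C20 unit. The alkene geometry does not matter, since hydrogenation removes it.

Aldehyde 3 is o-vanillin 1 silylated on its hydroxyl with chloride 2. The silyl group goes on first because the acidic phenol would quench the ylide, and a bulky triisopropylsilyl group is chosen because it must pass a strong base, a hydrogenation, a basic peroxide oxidation and a basic alkylation before removal. Salt 5 comes from 1-bromoicosane 4 by quaternisation of a triarylphosphine.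

## Alternatives that were turned down

Alternative 1: The benzene ring is opened between C1 and C6 and traced back to an acyclic tetraketide, methyl 3,5,7-trioxooctacosanoate A1. In the forward key step, dilute aqueous alkali would generate the enolate at C2 of A1 (between ester and ketone), which adds to the C7 ketone carrying the chain; loss of water and enolisation give methyl 6-heneicosyl-2,4-dihydroxybenzoate A2.
- For: ring and chain arrive together from cheap acylation chemistry without a precious metal, and the ring positions are fixed by the carbon chain, so there is no C–H site selectivity to secure. On that point it is stronger than the chosen plan.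
- Against: the fold gives a resorcinol pattern. The two hydroxyls of A2 become O2 and O4, O1 is missing, and the ester carbon that marks C1 must be degraded to oxygen (reduction to the aldehyde level, aryl-to-oxygen migration of the Dakin or Baeyer–Villiger type, hydrolysis) after both hydroxyls are methylated, one of them chelated to the ester and slow to react. That is four to five steps after the key step and one carbon installed only to be excised. A1 is a mixture of tautomers, needs polyanion acylation, and can close in the Claisen sense or lactonise instead.
- Comparison: the chosen route buys the ring with O1, O2 and the C6 carbon in place, adds one oxygen, and needs seven steps in all.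

Alternative 2: Ring bonds C1–C2 and C5–C6 are cut. C2 to C5 with both methoxy groups come from the Birch-derived 1,3-dimethoxycyclohexa-1,3-diene A3, and C1 and C6 come from pentacos-3-yn-2-one A4, whose acetyl group is the latent O1. In the forward key step a Diels–Alder addition joins the methoxy-bearing diene terminus to the acetyl-bearing alkyne carbon and the more nucleophilic unsubstituted terminus to the chain-bearing carbon. The bicyclo[2.2.2]octadiene then expels its saturated two-carbon bridge as a gaseous alkene on heating (Alder–Rickert) to give 1-(2-heneicosyl-4,6-dimethoxyphenyl)ethan-1-one A5; Baeyer–Villiger oxidation and ester cleavage would finish.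
- For: it is highly convergent, the polarity of the cycloaddition places every substituent, and O1 is distinct from the methoxy oxygens from the start because it enters as acetyl. In convergence and certainty of the oxygen pattern it is as strong as or stronger than the chosen plan, and its step count is comparable.
- Against: A4 is an internal ynone with a long chain on its β-carbon, a far weaker dienophile than a terminal one. The prolonged heating it would need is what the acid- and heat-sensitive bis-enol ether A3 tolerates least, and A3 must first be equilibrated from its unconjugated Birch isomer. A4 requires a C23 alkyne that is not a commodity, and the final peracid step acts on a di-ortho-substituted ketone in competition with oxidation of a very electron-rich ring.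
- Comparison: the chosen route keeps every step near room temperature or at 80 °C on robust intermediates, takes the chain from a commodity C20 bromide, and puts its risk in one catalytic step with a simple steric rule.

Alternative 3: Ring bond C4–C5 is cut and the arene is traced back to a four-membered ring, racemic 4-(tert-butyldimethylsilyloxy)-3-methoxy-4-(tricos-1-en-2-yl)cyclobut-2-en-1-one A6, itself from addition of a 2-metallated 1-alkene to a semisquaric ester and silylation. In the forward key step, heating A6 in an aromatic solvent opens the cyclobutenone in a 4π electrocyclic step to a dienylketene. The ketene carbon (future C4) then bonds to the terminal methylene (future C5) in a 6π closure, and tautomerisation gives 4-(tert-butyldimethylsilyloxy)-3-heneicosyl-5-methoxyphenol A7, the tert-butyldimethylsilyl analogue of 10, with the same two-step endgame.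
- For: the substitution pattern is built in, the conditions are neutral and thermal, no precious metal is used, and the para oxygens are differentiated in the same way as in the chosen plan. On certainty of regiochemistry it is stronger.
- Against: the work moves into A6. The semisquaric ester is a costly speciality building block, the C23 alkenyl metal needs several steps from a long-chain acid and must be added at low temperature where C21-chain compounds barely dissolve, and a stereocentre is made only to be destroyed. About ten steps result.
- Comparison: the chosen route reaches the same kind of intermediate, 10, in five steps from o-vanillin 1 with a purchased ring.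

Key step: step 5

## Route

Remark: alkene 7 is expected as a Z/E mixture and is drawn as its Z isomer; both isomers give 8 in step 4.

Step 1
Reactants: 1 o-vanillin (2-hydroxy-3-methoxybenzaldehyde); 2 triisopropylsilyl chloride
Product: 3 3-methoxy-2-(triisopropylsilyloxy)benzaldehyde
Conditions: imidazole, DMF, rt to 40 °C
Reagents that add atoms: none
Why: Silylation of a phenol by substitution at silicon through the N-silylimidazolium ion; the hydroxyl is acidic enough for imidazole, and the triisopropylsilyl group, once flanked by two ortho substituents, should withstand the basic steps that follow.

Step 2
Reactants: 4 1-bromoicosane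
Product: 5 icosyltriphenylphosphonium bromide
Conditions: PPh3, toluene, 110 °C; trituration with Et2O
Reagents that add atoms: triphenylphosphine, c1ccc(cc1)P(c1ccccc1)c1ccccc1
Why: SN2 quaternisation of the phosphine by an unhindered primary bromide, the standard preparation of a Wittig salt; the long chain only lowers the rate, which heat and concentration make up for.

Step 3
Reactants: 5 icosyltriphenylphosphonium bromide; 3 3-methoxy-2-(triisopropylsilyloxy)benzaldehyde
Product: 7 triisopropyl[2-(heneicos-1-en-1-yl)-6-methoxyphenoxy]silane (Z/E mixture), via icosylidenetriphenylphosphorane 6 (not isolated)
Conditions: NaN(SiMe3)2, THF, 0 °C; then 3, 0 °C to rt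
Reagents that add atoms: none
Why: Wittig olefination of an aromatic aldehyde with a non-stabilised ylide through an oxaphosphetane; the hindered amide base should not attack silicon, and the alkene geometry (mainly Z expected) is of no consequence because step 4 removes it.

Step 4
Reactants: 7 triisopropyl[2-(heneicos-1-en-1-yl)-6-methoxyphenoxy]silane
Product: 8 triisopropyl(2-heneicosyl-6-methoxyphenoxy)silane
Conditions: H2 (1 atm), 10% Pd/C, EtOAc, rt
Reagents that add atoms: none
Why: Heterogeneous catalytic hydrogenation of a 1,2-disubstituted styrene-type alkene; the aryl ethers and the silyl ether are inert, and both alkene isomers converge on one saturated chain.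

Step 5
Reactants: 8 triisopropyl(2-heneicosyl-6-methoxyphenoxy)silane
Product: 10 3-heneicosyl-5-methoxy-4-(triisopropylsilyloxy)phenol, via aryl pinacol boronate 9 (not isolated)
Conditions: [Ir(OMe)(cod)]2 (1.5 mol%), 4,4'-di-tert-butyl-2,2'-bipyridine (3 mol%), B2pin2 (1.0 equiv), THF, 80 °C; then NaBO3·4H2O, THF/H2O, rt
Reagents that add atoms: bis(pinacolato)diboron, CC1(C)OB(OC1(C)C)B1OC(C)(C)C(C)(C)O1; sodium perborate NaBO3, [Na+].[O-]OB=O
Why: The reaction is the iridium-catalysed aromatic C–H borylation followed by oxidation of the aryl boronate in the same flask, a known sequence for turning 1,2,3-trisubstituted arenes into 3,4,5-trisubstituted phenols. [Ir(OMe)(cod)]2, the bipyridine and B2pin2 form a bipyridine-ligated tris(boryl) complex of trivalent iridium, which cleaves an aryl C–H bond to a pentavalent iridium aryl hydride and releases aryl boronate 9 by C–B reductive elimination, after which B2pin2 restores the tris(boryl) species. The selectivity needed is C4 over C3 and C5 and is steric: the crowded iridium centre does not reach a C–H bond next to a substituent, C3 lies beside the methoxy group and C5 beside the benzylic CH2 of the chain, and only C4 has hydrogen on both sides. The sp3 C–H bonds of the chain and of the isopropyl groups should not react with this catalyst at 80 °C. In the second stage the hydroperoxide released from NaBO3 adds to boron, the aryl group shifts from boron to oxygen with loss of hydroxide, and hydrolysis of the aryl borate gives phenol 10. The bulky silyl ether on O1, shielded by two ortho substituents, should survive the weakly basic perborate medium, so O4 appears free while O1 stays masked. No ring is closed and no stereocentre is formed; the step makes the C4–O bond.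

Step 6
Reactants: 10 3-heneicosyl-5-methoxy-4-(triisopropylsilyloxy)phenol
Product: 11 (2-heneicosyl-4,6-dimethoxyphenoxy)triisopropylsilane
Conditions: MeI, K2CO3, acetone, 40 °C, argon
Reagents that add atoms: methyl iodide, CI
Why: Williamson ether synthesis on the only free hydroxyl, which is unhindered; O1 is silylated, so the two para oxygens never compete, and anhydrous carbonate in acetone should be mild enough to leave the hindered aryl silyl ether in place.

Step 7
Reactants: 11 (2-heneicosyl-4,6-dimethoxyphenoxy)triisopropylsilane
Product: 12 6-n-heneicosyl-2,4-dimethoxyphenol
Conditions: Bu4NF, AcOH, THF, 0 °C to rt, argon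
Reagents that add atoms: none
Why: Fluoride-induced cleavage of an aryl silyl ether, driven by the Si–F bond and the good phenoxide leaving group; acetic acid protonates the phenoxide as it forms, so the oxidisable product is not left as its anion.

## Compound list

1 | o-vanillin (2-hydroxy-3-methoxybenzaldehyde) | COc1cccc(C=O)c1O | starting material
2 | triisopropylsilyl chloride | CC(C)[Si](Cl)(C(C)C)C(C)C | starting material
3 | 3-methoxy-2-(triisopropylsilyloxy)benzaldehyde | COc1cccc(C=O)c1O[Si](C(C)C)(C(C)C)C(C)C | intermediate
4 | 1-bromoicosane | CCCCCCCCCCCCCCCCCCCCBr | starting material
5 | icosyltriphenylphosphonium bromide | CCCCCCCCCCCCCCCCCCCC[P+](c1ccccc1)(c1ccccc1)c1ccccc1.[Br-] | intermediate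
6 | icosylidenetriphenylphosphorane (ylide, not isolated) | CCCCCCCCCCCCCCCCCCCC=P(c1ccccc1)(c1ccccc1)c1ccccc1 | intermediate
7 | triisopropyl[2-(heneicos-1-en-1-yl)-6-methoxyphenoxy]silane (Z/E mixture, Z isomer drawn) | C(/CCCCCCCCCCCCCCCCCCC)=C/c1cccc(OC)c1O[Si](C(C)C)(C(C)C)C(C)C | intermediate
8 | triisopropyl(2-heneicosyl-6-methoxyphenoxy)silane | CCCCCCCCCCCCCCCCCCCCCc1cccc(OC)c1O[Si](C(C)C)(C(C)C)C(C)C | intermediate
9 | 2-[3-heneicosyl-5-methoxy-4-(triisopropylsilyloxy)phenyl]-4,4,5,5-tetramethyl-1,3,2-dioxaborolane (aryl pinacol boronate, not isolated) | CCCCCCCCCCCCCCCCCCCCCc1cc(B2OC(C)(C)C(C)(C)O2)cc(OC)c1O[Si](C(C)C)(C(C)C)C(C)C | intermediate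
10 | 3-heneicosyl-5-methoxy-4-(triisopropylsilyloxy)phenol | CCCCCCCCCCCCCCCCCCCCCc1cc(O)cc(OC)c1O[Si](C(C)C)(C(C)C)C(C)C | intermediate
11 | (2-heneicosyl-4,6-dimethoxyphenoxy)triisopropylsilane | CCCCCCCCCCCCCCCCCCCCCc1cc(OC)cc(OC)c1O[Si](C(C)C)(C(C)C)C(C)C | intermediate
12 | 6-n-heneicosyl-2,4-dimethoxyphenol | CCCCCCCCCCCCCCCCCCCCCc1cc(OC)cc(OC)c1O | target

## Step count and least certain steps

Total step count: 7. Longest linear sequence: 6 steps (from 1 through steps 1, 3, 4, 5, 6, 7; equally from 4 through steps 2 to 7).

Step 5 (key step). The borylation may stall, because the catalyst is sensitive to traces of phosphorus compounds carried over from step 3 and the substrate is bulky. Site selectivity may also erode toward C3 beside the small methoxy group, and the oxidation stage may strip the silyl group or oxidise the electron-rich silyloxyphenol further to a quinone. The fallback replaces C–H borylation by electrophilic substitution directed by a free hydroxyl, followed by Ullmann-type ether formation. It sets out from 8, whose silyl ether is cleaved with Bu4NF/AcOH in THF to give 2-heneicosyl-6-methoxyphenol F1. N-Bromosuccinimide (1.0 equiv, CH2Cl2/MeCN, 0 °C) should then brominate para to the free hydroxyl, whose two ortho positions are occupied, to give 4-bromo-2-heneicosyl-6-methoxyphenol F2. Copper-catalysed methoxylation of this bromophenol (NaOMe, CuBr, MeOH/DMF, 110 °C) leads directly to the target, so the fallback comes back to the route at 12 and steps 6 and 7 fall away.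

Step 3. Addition of the ylide to the hindered, electron-rich aldehyde may be slow, the waxy salt and ylide may dissolve poorly, and the basic medium may remove or shift the silyl group, which is activated by the ortho formyl group. The fallback uses carbonyl addition and ionic deoxygenation instead of olefination. It sets out from 4, which with Mg in THF gives icosylmagnesium bromide F3. Addition of F3 to aldehyde 3 (THF, 0 °C, NH4Cl work-up) should give racemic 1-[3-methoxy-2-(triisopropylsilyloxy)phenyl]heneicosan-1-ol F4. Et3SiH and CF3CO2H in CH2Cl2 at 0 °C remove the benzylic hydroxyl through the aryl-stabilised cation, and the fallback comes back at 8 without passing through 5, 6 and 7.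

Step 6. Carbonate or the phenoxide may cleave the silyl ether, after which O1 would be methylated as well, and the phenoxide may be oxidised by adventitious air. The fallback sets out from 10 and uses a Mitsunobu etherification with methanol (PPh3, diisopropyl azodicarboxylate, THF, 0 °C to rt). Here methanol is activated as an alkoxyphosphonium ion and the phenol acts as the acid component, so no carbonate and no standing phenoxide are present. No new compound is made, and the fallback comes back at 11.

Step 1. Silylation may remain incomplete, because the hydroxyl is hydrogen-bonded to the formyl oxygen and crowded by two ortho groups, and the silyl group of 3 may be lost hydrolytically on work-up or chromatography, the ortho formyl group making the phenoxide a good leaving group. The fallback puts olefination before protection. It sets out from 1, which is converted to its sodium salt with NaN(SiMe3)2 in THF and treated with ylide 6 (from 5) to give 2-(heneicos-1-en-1-yl)-6-methoxyphenol F5 as a Z/E mixture. F5 no longer carries a formyl group and is silylated with 2 (imidazole, DMF), and the fallback comes back at 7.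

## Further compounds

F1 | step 5 | 2-heneicosyl-6-methoxyphenol | CCCCCCCCCCCCCCCCCCCCCc1cccc(OC)c1O
F2 | step 5 | 4-bromo-2-heneicosyl-6-methoxyphenol | CCCCCCCCCCCCCCCCCCCCCc1cc(Br)cc(OC)c1O
F3 | step 3 | icosylmagnesium bromide | CCCCCCCCCCCCCCCCCCCC[Mg]Br
F4 | step 3 | 1-[3-methoxy-2-(triisopropylsilyloxy)phenyl]heneicosan-1-ol (racemic) | CCCCCCCCCCCCCCCCCCCCC(O)c1cccc(OC)c1O[Si](C(C)C)(C(C)C)C(C)C
F0 | step 6 | none | none
F5 | step 1 | 2-(heneicos-1-en-1-yl)-6-methoxyphenol (Z/E mixture, Z isomer drawn) | C(/CCCCCCCCCCCCCCCCCCC)=C/c1cccc(OC)c1O
A1 | alternative 1 | methyl 3,5,7-trioxooctacosanoate | CCCCCCCCCCCCCCCCCCCCCC(=O)CC(=O)CC(=O)CC(=O)OC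
A2 | alternative 1 | methyl 6-heneicosyl-2,4-dihydroxybenzoate | CCCCCCCCCCCCCCCCCCCCCc1cc(O)cc(O)c1C(=O)OC
A3 | alternative 2 | 1,3-dimethoxycyclohexa-1,3-diene | COC1=CC(OC)=CCC1
A4 | alternative 2 | pentacos-3-yn-2-one | CCCCCCCCCCCCCCCCCCCCCC#CC(C)=O
A5 | alternative 2 | 1-(2-heneicosyl-4,6-dimethoxyphenyl)ethan-1-one | CCCCCCCCCCCCCCCCCCCCCc1cc(OC)cc(OC)c1C(C)=O
A6 | alternative 3 | 4-(tert-butyldimethylsilyloxy)-3-methoxy-4-(tricos-1-en-2-yl)cyclobut-2-en-1-one (racemic) | CCCCCCCCCCCCCCCCCCCCCC(=C)C1(O[Si](C)(C)C(C)(C)C)C(OC)=CC1=O
A7 | alternative 3 | 4-(tert-butyldimethylsilyloxy)-3-heneicosyl-5-methoxyphenol | CCCCCCCCCCCCCCCCCCCCCc1cc(O)cc(OC)c1O[Si](C)(C)C(C)(C)C
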